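Readings and results stem from a simulated flask with made-up constants.

The midnight flask cannot have levelled off for want of X: at 30.0 min D reads 10.0%, and the other 90.0% of the charge is far more than the D made.

| setting | midnight | dawn | flask |
|---|---|---|---|
| X | 0.40 M | 0.40 M | 0.40 M |
| G | 10 mM | 20 mM | 10 mM |
| temperature | 0 °C | −5 °C | 0 °C |
| remark | the very flask that is asked about, followed so far | run made earlier |  |
| time |  |  | 50 min |

- midnight (time / min: D / %): 1.50: 1.4; 5.00: 5.7; 8.00: 7.8; 12.0: 8.9; 20.0: 9.6; 25.0: 9.9; 30.0: 10.0
- dawn (time / min: D / %): 0.667: 0.8; 1.33: 1.2; 2.00: 2.4; 3.00: 4.1; 4.00: 5.4; 5.00: 6.3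

(scatter of a reading: 0.3 percentage points)

- maple: at 50 min raise the temperature by 15 K, then wait 25 min
- oak: at 50 min take out 90% of the D then present, then wait 25 min
- birch: at 50 min add G, 100% of the amount charged, then wait 25 min
- elm: change nothing and wait 25 min more

1. D, in percent of the X first charged, at 50 min
2. the option that brings most further D ("none" if no option brings more than 2 percentage points) (maple / oak / birch / elm / none)
3. D present, with what was taken out counted in, in percent of the X first charged, after maple
4. D present, with what was taken out counted in, in percent of the X first charged, after birch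

- solid, in amounts per volume of the solution: X
- D taken out counts as made
- the numbers in the tables scatter with a standard deviation of 0.3 percentage points
- at the start none of X is in solution
- additions bring no volume worth counting

Two chemists dispute what stands behind that flat line. The first says X and D have come to a balance, and G merely hurries the flask there. Her evidence is dawn, with twice the G and colder, which reads 6.3% at 5.00 min against midnight's 5.7% at 5.00 min, so D has not followed G. Take D out, she says, and it refills.

The second says G stops working. Dawn, he answers, went from 5.4% to 6.3% in its last two readings, with a scatter of 0.3 percentage points, so it shows a climb and no ceiling. Divide the rate of making D by the rate of losing G and the minutes drop out. What remains is the D made per G charged, the turnover number, here 10.0% of 0.40 M over 10 mM, or 4.00.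

I side with the second. On my reckoning [D] stays near 40.0 mM, which is 10.0% at 50 min. Maple, oak and elm then bring nothing, while birch's 10.0 mM of G, at 4.00 each, lifts D to 20.0%.

The forecast took the first side, “the plateau is an equilibrium with X held by excess solid”, and gave 10% now, oak as best, 15.5% after maple and 10.1% after birch.

The flask gives 9.80% now and 9.80% after maple, and birch is best at 14.9%, while oak and elm add 0 points.

    J + G → Q (k = 2.20 M⁻¹ s⁻¹, Ea = 56.0 kJ mol⁻¹)
    X ⇌ J, rate k2*(cs2 - [J]) while solid is left; crystals form when [J] > cs2 (solubility = 16.0 mM, k = 0.00990 s⁻¹)
    G + D → L (k = 0.120 M⁻¹ s⁻¹, Ea = 36.0 kJ mol⁻¹)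
    Q → G + D (k = 12.0 s⁻¹, Ea = 54.0 kJ mol⁻¹)
    G → Z (k = 0.00130 s⁻¹, Ea = 90.0 kJ mol⁻¹)
    (constants at 0 °C)

Q gave G and D while G lasted: half of that step's turnover up to 50 min was done by 4.57 min, and at 25.0 min G stood at 0.0552% of its charge, with 58.6% in L and 41.3% in Z. After that J at 4.00% and solid X at 84.7% stood beside 0% G, and D still read 9.80% at 500 min. The first's view gives the right flat line for this flask left untouched, but no further: oak added 0 points, so the D taken out did not refill. My birch figure ran high: the added G delivered 2.06 D per G, half of 4.00.

Take a neighbour flask with the same G but 0.68 M of X. There 4.00 per G gives 40.0 mM of D, or 5.88% of its X, and the computed flask reads 5.76% at 50 min.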